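**Retrosynthetic overview**
1. Griffinone A ⇒ break O1–C2 (retro-oxa-Michael). Ring C closes last: the ring A enol oxygen of a dearomatised chalcone adds to Cβ of its cinnamoyl group under a chiral bifunctional catalyst, the laboratory counterpart of chalcone isomerase. This single step sets C2 (S).
2. Dearomatised chalcone ⇒ break Cα=Cβ (retro-Claisen–Schmidt): benzaldehyde (ring B) plus the gem-diprenyl acetyl cyclohexadienone.
3. Acetyl cyclohexadienone ⇒ break both C8–CH2 bonds (retro dearomative C-prenylation, the counterpart of two prenyl transfers to one carbon): 2',4'-dihydroxy-6'-methoxyacetophenone plus two prenyl bromide.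
4. Ring order: rings A and B are bought as arenes, ring A is dearomatised in the first step, and ring C is the only ring formed, in the last step.

Assumption: ketone 1 is bought as a catalogue building block. The facial sense of the catalyst in step 3 is assigned by analogy with conjugate additions to chalcones and is checked on the first run by chiral HPLC and electronic circular dichroism.

**Step 1**
Reactants: 1 1-(2,4-dihydroxy-6-methoxyphenyl)ethan-1-one (2',4'-dihydroxy-6'-methoxyacetophenone); 2 1-bromo-3-methylbut-2-ene (prenyl bromide)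
Product: 4 4-acetyl-5-hydroxy-3-methoxy-6,6-bis(3-methylbut-2-en-1-yl)cyclohexa-2,4-dien-1-one, via monoprenyl ketone 3 (not isolated)
Conditions: 2 (2.1 equiv), KOH (3.2 equiv), H2O, vigorous stirring, 0 °C to rt, 16 h; cold dilute aq. HCl to pH 3; SiO2
Reagents that add atoms: prenyl bromide 2, CC(C)=CCBr
Why: Dearomative double C-alkylation (nuclear prenylation) of a phenolate dianion, in which C3 lies between the two oxyanions and is the established site of nuclear alkylation in 2,4-dihydroxyacylbenzenes, water hydrogen-bonds the oxygens and disfavours O-prenylation, and the second SN2 alkylation at C3 gives the delocalised mono-anion of vinylogous acid 4, which is too weak a nucleophile to take a third prenyl group quickly; no stereocentre is formed.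

**Step 2**
Reactants: 4 4-acetyl-5-hydroxy-3-methoxy-6,6-bis(3-methylbut-2-en-1-yl)cyclohexa-2,4-dien-1-one; 5 benzaldehyde
Product: 7 5-hydroxy-3-methoxy-6,6-bis(3-methylbut-2-en-1-yl)-4-[(2E)-3-phenylprop-2-enoyl]cyclohexa-2,4-dien-1-one, via aldol adduct 6 (not isolated)
Conditions: 5 (1.5 equiv), 50% aq. KOH, EtOH, rt, 24–48 h, dark; cold dilute aq. HCl to pH 3–4; rapid SiO2
Reagents that add atoms: benzaldehyde 5, O=Cc1ccccc1
Why: Claisen–Schmidt aldol condensation, in which the ring of 4 sits as its delocalised anion (so the vinylogous methyl ester is not saponified), the acetyl CH3 is the only enolisable position, benzaldehyde cannot enolise, and E1cB loss of hydroxide from 6 gives the conjugated (E)-enone, which stays ring-open in base as its stabilised anion; no stereocentre remains in 7.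

**Step 3**
Reactants: 7 5-hydroxy-3-methoxy-6,6-bis(3-methylbut-2-en-1-yl)-4-[(2E)-3-phenylprop-2-enoyl]cyclohexa-2,4-dien-1-one
Product: 8 griffinone A, (2S)-5-methoxy-8,8-bis(3-methylbut-2-en-1-yl)-2-phenyl-2,3-dihydro-4H-chromene-4,7(8H)-dione
Conditions: N-[3,5-bis(trifluoromethyl)phenyl]-N'-[(9R)-6'-methoxycinchonan-9-yl]thiourea (quinidine-derived, 10 mol %), PhMe (0.05 mol/L), 0 °C, 48–96 h (HPLC control); SiO2 plug to remove the catalyst; recrystallise (hexane/EtOAc)
Reagents that add atoms: none
Why: Proposed new method: a chalcone-isomerase-like 6-endo-trig intramolecular oxa-Michael addition in which the quinuclidine nitrogen takes the acidic enol proton of 7 (acidity comparable with the 2'-OH of acylphloroglucinol chalcones), the thiourea N–H pair binds the cinnamoyl carbonyl of the s-trans enone rotamer as an oxyanion hole, the ion-paired enolate oxygen is delivered to the Si face of Cβ and the ammonium proton then quenches the C3 enolate, which sets C2 as S; closure is favoured because the flanking methoxy group and the gem-diprenyl carbon twist the cinnamoyl group out of conjugation, C4a is blocked so only O-attack is possible, the non-polar medium, low temperature and prompt catalyst removal limit retro-Michael racemisation, the acid-sensitive prenyl groups are untouched, and the closest known reaction type is the cinchona-thiourea-catalysed enantioselective cyclisation of 2'-hydroxychalcones (and their α-carboxylate-activated analogues) to flavanones, extended here from a phenol to a non-aromatic enol nucleophile.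

**Compound list**
1 | 1-(2,4-dihydroxy-6-methoxyphenyl)ethan-1-one | COc1cc(O)cc(O)c1C(C)=O | starting material
2 | 1-bromo-3-methylbut-2-ene (prenyl bromide) | CC(C)=CCBr | starting material
3 | 1-[2,4-dihydroxy-6-methoxy-3-(3-methylbut-2-en-1-yl)phenyl]ethan-1-one | COc1cc(O)c(CC=C(C)C)c(O)c1C(C)=O | intermediate
4 | 4-acetyl-5-hydroxy-3-methoxy-6,6-bis(3-methylbut-2-en-1-yl)cyclohexa-2,4-dien-1-one | COC1=CC(=O)C(CC=C(C)C)(CC=C(C)C)C(O)=C1C(C)=O | intermediate
5 | benzaldehyde | O=Cc1ccccc1 | starting material
6 | 5-hydroxy-4-(3-hydroxy-3-phenylpropanoyl)-3-methoxy-6,6-bis(3-methylbut-2-en-1-yl)cyclohexa-2,4-dien-1-one (racemic) | COC1=CC(=O)C(CC=C(C)C)(CC=C(C)C)C(O)=C1C(=O)CC(O)c1ccccc1 | intermediate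
7 | 5-hydroxy-3-methoxy-6,6-bis(3-methylbut-2-en-1-yl)-4-[(2E)-3-phenylprop-2-enoyl]cyclohexa-2,4-dien-1-one | COC1=CC(=O)C(CC=C(C)C)(CC=C(C)C)C(O)=C1C(=O)/C=C/c1ccccc1 | intermediate
8 | griffinone A, (2S)-5-methoxy-8,8-bis(3-methylbut-2-en-1-yl)-2-phenyl-2,3-dihydro-4H-chromene-4,7(8H)-dione | COC1=CC(=O)C(CC=C(C)C)(CC=C(C)C)C2=C1C(=O)C[C@@H](c1ccccc1)O2 | target

**Total step count:** 3. **Longest linear sequence:** 3.

**Steps most likely to fail**

**Step 3 (highest risk).**
- The chelated enol may be too weak a nucleophile.
- The closure may stop at an equilibrium.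
- A reversible addition may erode the ee.

Unreacted 7 is acidic. A brief cold NaHCO3 wash returns it for recycling and leaves neutral 8 in the organic layer. If the first run gives 2R, the quinine-derived pseudoenantiomer N-[3,5-bis(trifluoromethyl)phenyl]-N'-[(8α,9S)-6'-methoxycinchonan-9-yl]thiourea is used instead.

The fallback sets out from 4 and comes back to the route at 8. It makes C2–phenyl, not O1–C2, the stereodefining bond. Ketone 4 is heated with tert-butoxybis(dimethylamino)methane in toluene to give the enaminone F1. Warm acetic acid closes this to the dearomatised chromone F2. Phenylboronic acid is then added across C2=C3 with [Rh(OH)(cod)]2 (monovalent rhodium) in toluene at rt without added base. The ligand is the antipode of an electron-poor MeO-BIPHEP-type diphosphine that gives the 2S product. The fully substituted methoxy-enone carbon of ring A does not compete as an acceptor.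

**Step 1.** About 30–40% of 4 is expected. Attack at C5 (3,5-diprenyl arene), O-prenylation and a third alkylation compete. The bulky prenyl bromide may also avoid the already substituted C3.

The fallback sets out from 1 and comes back at 4. It uses allyl as a small prenyl surrogate. Allyl bromide (2.1 equiv) in aqueous KOH passes through the 3-allyl ketone F3. It attacks the substituted C3 more readily and gives the gem-diallyl dienone F4. Cross-metathesis follows with excess 2-methylbut-2-ene and second-generation Grubbs catalyst RuCl2(=CHPh)(PCy3)(H2IMes) in CH2Cl2 at 40 °C. This converts both allyl groups into prenyl groups, through the allyl prenyl dienone F5, and gives 4.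

**Step 2.** Retro-Claisen loss of the acetyl group, saponification of the vinylogous ester, or a sluggish second deprotonation of the anion of 4 may spoil the condensation. Neutral 7 may also start to cyclise racemically during an acidic work-up.

The fallback sets out from 1 and comes back at 7. It makes the enone on the simple arene and dearomatises afterwards. Ketone 1 and 5 in KOH/EtOH give, through the aromatic aldol adduct F6, the chalcone cardamonin F7. The dianion of this chalcone is then prenylated twice at C3' with 2 in aqueous KOH, through 3'-prenylcardamonin F8. Cold acidification delivers 7.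

**Further compounds**
F1 | step 3 | 4-[(2E)-3-(dimethylamino)prop-2-enoyl]-5-hydroxy-3-methoxy-6,6-bis(3-methylbut-2-en-1-yl)cyclohexa-2,4-dien-1-one | COC1=CC(=O)C(CC=C(C)C)(CC=C(C)C)C(O)=C1C(=O)/C=C/N(C)C
F2 | step 3 | 5-methoxy-8,8-bis(3-methylbut-2-en-1-yl)-4H-chromene-4,7(8H)-dione | COC1=CC(=O)C(CC=C(C)C)(CC=C(C)C)C2=C1C(=O)C=CO2
F3 | step 1 | 1-[2,4-dihydroxy-6-methoxy-3-(prop-2-en-1-yl)phenyl]ethan-1-one | COc1cc(O)c(CC=C)c(O)c1C(C)=O
F4 | step 1 | 4-acetyl-5-hydroxy-3-methoxy-6,6-di(prop-2-en-1-yl)cyclohexa-2,4-dien-1-one | COC1=CC(=O)C(CC=C)(CC=C)C(O)=C1C(C)=O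
F5 | step 1 | 4-acetyl-5-hydroxy-3-methoxy-6-(3-methylbut-2-en-1-yl)-6-(prop-2-en-1-yl)cyclohexa-2,4-dien-1-one (racemic) | COC1=CC(=O)C(CC=C)(CC=C(C)C)C(O)=C1C(C)=O
F6 | step 2 | 1-(2,4-dihydroxy-6-methoxyphenyl)-3-hydroxy-3-phenylpropan-1-one (racemic) | COc1cc(O)cc(O)c1C(=O)CC(O)c1ccccc1
F7 | step 2 | cardamonin, (2E)-1-(2,4-dihydroxy-6-methoxyphenyl)-3-phenylprop-2-en-1-one | COc1cc(O)cc(O)c1C(=O)/C=C/c1ccccc1
F8 | step 2 | (2E)-1-[2,4-dihydroxy-6-methoxy-3-(3-methylbut-2-en-1-yl)phenyl]-3-phenylprop-2-en-1-one | COc1cc(O)c(CC=C(C)C)c(O)c1C(=O)/C=C/c1ccccc1
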